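## Retrosynthetic overview

1. Cyclohexene core: aldehyde 1 → silyl ether 2; phosphonate 3 (as its lithio derivative 4) → (E)-aryl diene 5. Methacrolein 6 is the dienophile; its CHO later becomes the CH=CH of the styryl link.
2. Key step: asymmetric Diels–Alder (adduct 7), desilylation (8) and hemiacetal closure in one flask give the cis-fused lactol 9. The cyclohexene and dihydropyran rings form together and both stereocentres are set.
3. Lactol 9 ⇒ ring-opened potassium phenoxide aldehyde 10 ⇒ vinyl phenol 11 (Wittig); phenol + ethyl propiolate 12 ⇒ pyranone ring of coumarin 13.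
4. Second coumarin: bought as 14 and iodinated to 15; the E-styryl bond of target 16 is the last bond made (Heck, 13 + 15).
5. Ring order: cyclohexene + pyranol (one operation) → pyranone of the first coumarin; the second coumarin bicycle is carried in intact.

Assumption: the SMILES is read as the (1R,6R)-cyclohex-2-en-1-yl enantiomer with aryl and styryl cis on the ring; 1, 3, 6, 12, 14 and both antipodes of the oxazaborolidine precatalyst are taken as catalogue items.

## Route

Step 1
Reactants: 1 2-hydroxy-4,6-dimethoxybenzaldehyde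
Product: 2 2-[(tert-butyldimethylsilyl)oxy]-4,6-dimethoxybenzaldehyde
Conditions: t-BuMe2SiCl (1.3 equiv), imidazole (2.5 equiv), DMF, rt
Reagents that add atoms: tert-butyldimethylsilyl chloride, CC(C)(C)[Si](C)(C)Cl
Why: Imidazole-promoted O-silylation (silyl ether protection) masks the chelated phenol so that neither the carbanion of step 2 nor the boron Lewis acid of step 3 meets a free OH; no stereocentre is involved.

Step 2
Reactants: 2 2-[(tert-butyldimethylsilyl)oxy]-4,6-dimethoxybenzaldehyde; 3 diethyl (2-methylprop-2-en-1-yl)phosphonate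
Product: 5 tert-butyl{3,5-dimethoxy-2-[(1E)-3-methylbuta-1,3-dien-1-yl]phenoxy}dimethylsilane, via lithiated phosphonate 4 (not isolated)
Conditions: 3 (1.3 equiv), n-BuLi, THF, −78 °C; then 2, DMPU, −78 °C to rt
Reagents that add atoms: none
Why: Horner–Wadsworth–Emmons olefination in which the allylic phosphonate carbanion attacks the aldehyde through its α-carbon and loses lithium diethyl phosphate, giving the conjugated diene with the E double bond favoured by equilibration of the adduct before elimination.

Step 3
Reactants: 5 tert-butyl{3,5-dimethoxy-2-[(1E)-3-methylbuta-1,3-dien-1-yl]phenoxy}dimethylsilane; 6 methacrolein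
Product: 9 (6aS,10aS)-1,3-dimethoxy-6a,9-dimethyl-6a,7,8,10a-tetrahydro-6H-benzo[c]chromen-6-ol, via silyl ether aldehyde 7 (not isolated), via hydroxy aldehyde 8 (not isolated)
Conditions: (3aS)-1-(2-methylphenyl)-3,3-diphenyltetrahydro-1H,3H-pyrrolo[1,2-c][1,3,2]oxazaborole (20 mol%), Tf2NH (18 mol%), 6 (4 equiv), CH2Cl2, −78 to −40 °C; evaporate volatiles; Bu4NF, AcOH, THF, 0 °C to rt
Reagents that add atoms: none
Why: Catalytic asymmetric Diels–Alder reaction under a Corey-type cationic oxazaborolidine: methacrolein bound s-trans to boron (formyl C–H···O contact, rear face stacked on a catalyst phenyl) is attacked on the exposed Re face of its α-carbon, the ortho/para orientation and the endo approach (formyl under the diene) put the aryl group cis to the formyl group so that both stereocentres (1S,2S in 7) are set here, and fluoride then frees the phenol, which adds to the neighbouring cis aldehyde to close the six-membered hemiacetal (cis-fused lactol, obtained as C6 epimers).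

Step 4
Reactants: 9 (6aS,10aS)-1,3-dimethoxy-6a,9-dimethyl-6a,7,8,10a-tetrahydro-6H-benzo[c]chromen-6-ol
Product: 11 2-[(1R,6R)-6-ethenyl-3,6-dimethylcyclohex-2-en-1-yl]-3,5-dimethoxyphenol, via potassium phenoxide aldehyde 10 (not isolated)
Conditions: Ph3PCH3Br (4 equiv), KOC(CH3)3 (5 equiv), THF, 0 °C to reflux; then aq. NH4Cl
Reagents that add atoms: methyltriphenylphosphonium bromide, C[P+](c1ccccc1)(c1ccccc1)c1ccccc1.[Br-]
Why: Wittig methylenation of a lactol, in which the alkoxide base opens the hemiacetal to the potassium phenoxide aldehyde that the ylide then methylenates; the α-carbon is quaternary and cannot epimerise, so both stereocentres pass through unchanged (the descriptors change only because the CIP priorities change).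

Step 5
Reactants: 11 2-[(1R,6R)-6-ethenyl-3,6-dimethylcyclohex-2-en-1-yl]-3,5-dimethoxyphenol; 12 ethyl propiolate
Product: 13 8-[(1R,6R)-6-ethenyl-3,6-dimethylcyclohex-2-en-1-yl]-5,7-dimethoxy-2H-chromen-2-one
Conditions: 12 (3 equiv), Pd(OAc)2 (5 mol%), NaOAc, HCO2H, rt
Reagents that add atoms: none
Why: Trost-type Pd-catalysed phenol–propiolate coumarin annulation (net ortho C–H addition across the alkyne, then lactonisation with loss of ethanol) can only close at the single free position ortho to the OH, which gives the 5,7-dimethoxy-8-substituted coumarin; formic acid at room temperature is mild enough for the two alkenes and no stereocentre is touched.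

Step 6
Reactants: 14 5,7-dimethoxy-2H-chromen-2-one
Product: 15 8-iodo-5,7-dimethoxy-2H-chromen-2-one
Conditions: N-iodosuccinimide (1.05 equiv), CF3CO2H (cat.), MeCN, rt
Reagents that add atoms: N-iodosuccinimide, O=C1CCC(=O)N1I
Why: Electrophilic aromatic iodination goes to C8, which is para to the 5-methoxy and ortho to the 7-methoxy group and less crowded than C6 between the two methoxy groups.

Step 7
Reactants: 13 8-[(1R,6R)-6-ethenyl-3,6-dimethylcyclohex-2-en-1-yl]-5,7-dimethoxy-2H-chromen-2-one; 15 8-iodo-5,7-dimethoxy-2H-chromen-2-one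
Product: 16 8-[(1R,6R)-6-[(E)-2-(5,7-dimethoxy-2-oxo-2H-chromen-8-yl)ethenyl]-3,6-dimethylcyclohex-2-en-1-yl]-5,7-dimethoxy-2H-chromen-2-one
Conditions: Pd(OAc)2 (10 mol%), Bu4NCl, NaHCO3, DMF, 90 °C
Reagents that add atoms: none
Why: Mizoroki–Heck coupling (Jeffery conditions): syn carbopalladation of the monosubstituted vinyl group puts the aryl on the terminal carbon, and syn β-hydride elimination, possible only from the new benzylic CH2, gives the E-styryl bond without touching the two stereocentres.

## Compound list

1 | 2-hydroxy-4,6-dimethoxybenzaldehyde | O=Cc1c(O)cc(OC)cc1OC | starting material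
2 | 2-[(tert-butyldimethylsilyl)oxy]-4,6-dimethoxybenzaldehyde | O=Cc1c(O[Si](C)(C)C(C)(C)C)cc(OC)cc1OC | intermediate
3 | diethyl (2-methylprop-2-en-1-yl)phosphonate | CCOP(=O)(CC(C)=C)OCC | starting material
4 | lithium salt of the α-carbanion of 3 (not isolated) | [Li+].CCOP(=O)([CH-]C(C)=C)OCC | intermediate
5 | tert-butyl{3,5-dimethoxy-2-[(1E)-3-methylbuta-1,3-dien-1-yl]phenoxy}dimethylsilane | C=C(C)/C=C/c1c(O[Si](C)(C)C(C)(C)C)cc(OC)cc1OC | intermediate
6 | methacrolein (2-methylprop-2-enal) | C=C(C)C=O | starting material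
7 | (1S,2S)-2-{2-[(tert-butyldimethylsilyl)oxy]-4,6-dimethoxyphenyl}-1,4-dimethylcyclohex-3-ene-1-carbaldehyde (not isolated) | O=C[C@@]1(C)CCC(C)=C[C@H]1c1c(O[Si](C)(C)C(C)(C)C)cc(OC)cc1OC | intermediate
8 | (1S,2S)-2-(2-hydroxy-4,6-dimethoxyphenyl)-1,4-dimethylcyclohex-3-ene-1-carbaldehyde (not isolated) | O=C[C@@]1(C)CCC(C)=C[C@H]1c1c(O)cc(OC)cc1OC | intermediate
9 | (6aS,10aS)-1,3-dimethoxy-6a,9-dimethyl-6a,7,8,10a-tetrahydro-6H-benzo[c]chromen-6-ol (C6 epimers) | OC3[C@@]1(C)CCC(C)=C[C@H]1c2c(O3)cc(OC)cc2OC | intermediate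
10 | potassium 2-[(1S,6S)-6-formyl-3,6-dimethylcyclohex-2-en-1-yl]-3,5-dimethoxyphenolate (not isolated) | [K+].O=C[C@@]1(C)CCC(C)=C[C@H]1c1c([O-])cc(OC)cc1OC | intermediate
11 | 2-[(1R,6R)-6-ethenyl-3,6-dimethylcyclohex-2-en-1-yl]-3,5-dimethoxyphenol | C=C[C@@]1(C)CCC(C)=C[C@H]1c1c(O)cc(OC)cc1OC | intermediate
12 | ethyl propiolate | C#CC(=O)OCC | starting material
13 | 8-[(1R,6R)-6-ethenyl-3,6-dimethylcyclohex-2-en-1-yl]-5,7-dimethoxy-2H-chromen-2-one | C=C[C@@]1(C)CCC(C)=C[C@H]1c1c(OC)cc(OC)c2ccc(=O)oc12 | intermediate
14 | 5,7-dimethoxy-2H-chromen-2-one | COc1cc(OC)c2ccc(=O)oc2c1 | starting material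
15 | 8-iodo-5,7-dimethoxy-2H-chromen-2-one | COc1cc(OC)c2ccc(=O)oc2c1I | intermediate
16 | 8-[(1R,6R)-6-[(E)-2-(5,7-dimethoxy-2-oxo-2H-chromen-8-yl)ethenyl]-3,6-dimethylcyclohex-2-en-1-yl]-5,7-dimethoxy-2H-chromen-2-one | COc1cc(OC)c2ccc(=O)oc2c1/C=C/[C@@]1(C)CCC(C)=C[C@H]1c1c(OC)cc(OC)c2ccc(=O)oc12 | target

## Step count and risks

Total steps: 7. Longest linear sequence: 6 steps (1 → 2 → 5 → 9 → 11 → 13 → 16); step 6 is a one-step side branch.

**Step 3 (most likely to fail).** The cationic boron acid may ionise the very electron-rich trialkoxyaryl diene. Bond formation at the aryl-bearing diene terminus creates a quaternary centre next to a crowded benzylic carbon and may become stepwise, which would erode the cis (endo) ratio and the ee. The facial sense rests on the pre-transition-state model; if it proves opposite, the (3aR) precatalyst is used.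

Fallback, setting out from 15 and returning at 13: Heck coupling of 15 with isoprene (Pd(OAc)2, Bu4NCl, NaHCO3, DMF, 80 °C) gives 5,7-dimethoxy-8-[(1E)-3-methylbuta-1,3-dien-1-yl]-2H-chromen-2-one F1. The same oxazaborolidinium-catalysed cycloaddition with 6 gives (1S,2S)-2-(5,7-dimethoxy-2-oxo-2H-chromen-8-yl)-1,4-dimethylcyclohex-3-ene-1-carbaldehyde F2. Wittig methylenation (Ph3P=CH2, 1.2 equiv, THF, −78 to 0 °C) then returns to the route at 13. Here the pyranone ring is carried through the cycloaddition, the aryl group is a weaker donor and there is no silyl ether or free phenol, so diene ionisation is much less of a threat.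

**Step 5.** Neat formic acid could add the phenol across the nearby trisubstituted ring alkene (chroman formation), and palladium hydride could reduce the vinyl group.

Fallback, setting out from 11 and returning at 13: ortho-formylation of the magnesium phenoxide (MgCl2, Et3N, paraformaldehyde, MeCN, reflux) at the only free ortho position gives 3-[(1R,6R)-6-ethenyl-3,6-dimethylcyclohex-2-en-1-yl]-2-hydroxy-4,6-dimethoxybenzaldehyde F3. Ketenylidenetriphenylphosphorane (Ph3P=C=C=O, toluene, 90 °C) then acylates the phenol and closes the pyranone by intramolecular Wittig reaction, returning to the route at 13 with no acid and no palladium.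

**Step 2.** The allylic phosphonate anion can also attack through its γ-carbon, and the doubly ortho-substituted aldehyde is a poor electrophile, so yield and E purity are uncertain.

Fallback, setting out from 2 and returning at 5: Wittig reaction with the stabilised ylide 1-(triphenylphosphoranylidene)propan-2-one (toluene, reflux) gives (3E)-4-{2-[(tert-butyldimethylsilyl)oxy]-4,6-dimethoxyphenyl}but-3-en-2-one F4 with secure E geometry. Methylenation of the ketone with Ph3P=CH2 (from Ph3PCH3Br and KOC(CH3)3, THF) returns to the route at 5.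

## Further compounds

F1 | step 3 | 5,7-dimethoxy-8-[(1E)-3-methylbuta-1,3-dien-1-yl]-2H-chromen-2-one | C=C(C)/C=C/c1c(OC)cc(OC)c2ccc(=O)oc12
F2 | step 3 | (1S,2S)-2-(5,7-dimethoxy-2-oxo-2H-chromen-8-yl)-1,4-dimethylcyclohex-3-ene-1-carbaldehyde | O=C[C@@]1(C)CCC(C)=C[C@H]1c1c(OC)cc(OC)c2ccc(=O)oc12
F3 | step 5 | 3-[(1R,6R)-6-ethenyl-3,6-dimethylcyclohex-2-en-1-yl]-2-hydroxy-4,6-dimethoxybenzaldehyde | C=C[C@@]1(C)CCC(C)=C[C@H]1c1c(O)c(C=O)c(OC)cc1OC
F4 | step 2 | (3E)-4-{2-[(tert-butyldimethylsilyl)oxy]-4,6-dimethoxyphenyl}but-3-en-2-one | CC(=O)/C=C/c1c(O[Si](C)(C)C(C)(C)C)cc(OC)cc1OC
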